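**Retrosynthetic overview**

1. Target ⇐ hydrogenolysis of its 7,4'-di-O-benzyl ether (the only protecting groups carried).
2. Ring C is the only ring built and is formed last (rings A and B are bought as benzenes): the O1–C2 and C3–O bonds come from Claisen–Schmidt condensation and Algar–Flynn–Oyamada oxidative cyclisation of an A-ring acetophenone with a B-ring aldehyde.
3. Side chain: the CH2–O bond and the (S) centre are made together by a new CuH-catalysed enantioselective anti-Markovnikov hydro-oxygenation of a 3-methylbut-3-enyl arene; the alkene comes from 4-(benzyloxy)-3-bromobenzaldehyde by Negishi coupling.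
4. A ring: 2,4-dihydroxy-6-methoxyacetophenone ⇒ 4-O-benzylation, para C–H oxygenation (Elbs), 5-O-methylation.

Assumption: (R)-DTBM-SEGPHOS is taken to give the (S) centre in step 3; if Mosher/HPLC analysis of the first run shows (R), the commercial (S)-ligand is used instead and nothing else changes.

**Step 1**
Reactants: 1 4-(benzyloxy)-3-bromobenzaldehyde
Product: 2 1-(benzyloxy)-2-bromo-4-(dimethoxymethyl)benzene
Conditions: HC(OMe)3 (1.5 equiv), p-TsOH·H2O (1 mol %), MeOH, rt, 2 h; Et3N quench
Reagents that add atoms: trimethyl orthoformate, COC(OC)OC; methanol, CO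
Why: Acid-catalysed acetalisation driven by the orthoester as water scavenger; it masks the aldehyde, which CuH/silane would otherwise reduce in step 3.

**Step 2**
Reactants: 2 1-(benzyloxy)-2-bromo-4-(dimethoxymethyl)benzene; 3 4-bromo-2-methylbut-1-ene
Product: 5 1-(benzyloxy)-4-(dimethoxymethyl)-2-(3-methylbut-3-en-1-yl)benzene, via (3-methylbut-3-en-1-yl)zinc bromide 4 (not isolated)
Conditions: 3 (1.5 equiv), Zn dust, LiCl, THF, 50 °C; then 2, Pd(OAc)2 (2 mol %), SPhos (4 mol %), THF, 50 °C
Reagents that add atoms: none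
Why: Negishi sp2–sp3 cross-coupling; LiCl-promoted zinc insertion gives a primary homoallylic zinc reagent that tolerates the acetal, and SPhos-ligated Pd couples ortho-alkoxy aryl bromides with primary alkylzincs without isomerising the alkene.

**Step 3**
Reactants: 5 1-(benzyloxy)-4-(dimethoxymethyl)-2-(3-methylbut-3-en-1-yl)benzene
Product: 7 (2S)-4-[2-(benzyloxy)-5-formylphenyl]-2-methylbutyl benzoate, via acetal benzoate 6 (not isolated)
Conditions: Cu(OAc)2 (5 mol %), (R)-DTBM-SEGPHOS (5.5 mol %), (MeO)2MeSiH (3 equiv), THF, 40 °C, (PhCO2)2 (1.5 equiv) in THF added over 12 h by syringe pump; then 1 M HCl, THF, rt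
Reagents that add atoms: dibenzoyl peroxide, O=C(OOC(=O)c1ccccc1)c1ccccc1; water, O
Why: Proposed new method: L*CuH (from Cu(OAc)2, the bisphosphine and the silane) adds syn across the unactivated 1,1-disubstituted alkene with Cu on the terminal CH2 and H on the internal carbon, the enantio-determining hydrocupration already established for this alkene class, which sets the (S) centre; the primary alkylcopper(I), which is the species the slowly fed peroxide meets, is captured by the O–O bond of dibenzoyl peroxide (oxidative addition or SET/rebound to an alkyl-Cu(III) benzoate, then C(sp3)–O reductive elimination as in Kharasch–Sosnovsky oxidations) to give the primary benzoate and L*Cu–O2CPh, which the silane turns back into L*CuH; the closest known reaction type is the CuH-catalysed enantioselective anti-Markovnikov hydroamination of 1,1-disubstituted alkenes with R2N–OBz electrophiles (and CuH hydroboration/oxidation), the new element being an O–O electrophile in place of the N–O one so that the C–O bond forms directly; the centre is β to the new C–O bond and cannot be scrambled by the capture step, and the acid work-up only unmasks the aldehyde.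

**Step 4**
Reactants: 8 1-(2,4-dihydroxy-6-methoxyphenyl)ethan-1-one
Product: 9 1-[4-(benzyloxy)-2-hydroxy-6-methoxyphenyl]ethan-1-one
Conditions: BnBr (1.05 equiv), K2CO3, acetone, reflux
Reagents that add atoms: benzyl bromide, BrCc1ccccc1
Why: Williamson etherification; the 2-OH is locked in a hydrogen bond to the ketone, so the free, more acidic 4-OH is benzylated selectively.

**Step 5**
Reactants: 9 1-[4-(benzyloxy)-2-hydroxy-6-methoxyphenyl]ethan-1-one
Product: 11 1-[4-(benzyloxy)-3,6-dihydroxy-2-methoxyphenyl]ethan-1-one, via aryl potassium sulfate 10 (not isolated)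
Conditions: K2S2O8 (1.1 equiv), aq KOH, pyridine, 10 °C → rt, 24 h; then 2 M HCl, Na2SO3, 80 °C, 30 min
Reagents that add atoms: potassium peroxodisulfate, [K+].[K+].[O-]S(=O)(=O)OOS(=O)(=O)[O-]
Why: Elbs persulfate oxidation: the phenolate is attacked by peroxodisulfate at its only free para carbon to give the aryl sulfate, which acid hydrolyses to the hydroquinone, so the new A-ring oxygen is placed without regiochemical ambiguity.

**Step 6**
Reactants: 11 1-[4-(benzyloxy)-3,6-dihydroxy-2-methoxyphenyl]ethan-1-one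
Product: 12 1-[4-(benzyloxy)-6-hydroxy-2,3-dimethoxyphenyl]ethan-1-one
Conditions: MeI (1.1 equiv), K2CO3, acetone, 40 °C, N2
Reagents that add atoms: iodomethane, CI
Why: Williamson methylation; the new OH is not chelated and is far more nucleophilic than the ketone-bound ortho OH, so one equivalent of MeI methylates it selectively.

**Step 7**
Reactants: 12 1-[4-(benzyloxy)-6-hydroxy-2,3-dimethoxyphenyl]ethan-1-one; 7 (2S)-4-[2-(benzyloxy)-5-formylphenyl]-2-methylbutyl benzoate
Product: 16 7-(benzyloxy)-2-{4-(benzyloxy)-3-[(3S)-4-hydroxy-3-methylbutyl]phenyl}-3-hydroxy-5,6-dimethoxy-4H-chromen-4-one, via hydroxy aldehyde 13 (not isolated), via chalcone 14 (not isolated), via dihydroflavonol 15 (not isolated)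
Conditions: KOH (50% aq, 10 equiv), EtOH, rt, 36 h; then 30% H2O2 (6 equiv), 0 °C → rt, 4 h, one pot; 2 M HCl work-up
Reagents that add atoms: hydrogen peroxide, OO
Why: Hydroxide first saponifies the benzoate (13) and then drives the Claisen–Schmidt condensation to chalcone 14; in the Algar–Flynn–Oyamada oxidation the 2'-phenolate adds to C-β (O1–C2 bond) and alkaline H2O2 hydroxylates C-α (C3–O bond) to dihydroflavonol 15, which excess peroxide dehydrogenates to the flavonol.

**Step 8**
Reactants: 16 7-(benzyloxy)-2-{4-(benzyloxy)-3-[(3S)-4-hydroxy-3-methylbutyl]phenyl}-3-hydroxy-5,6-dimethoxy-4H-chromen-4-one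
Product: 17 3,7-dihydroxy-2-{4-hydroxy-3-[(3S)-4-hydroxy-3-methylbutyl]phenyl}-5,6-dimethoxy-4H-chromen-4-one
Conditions: H2 (1 atm), 10% Pd/C, THF–MeOH (1:1), rt
Reagents that add atoms: none
Why: Pd-catalysed hydrogenolysis cleaves both aryl benzyl ethers; the flavonol core, the methyl ethers, the primary alcohol and the remote stereocentre are untouched.

**Compound list**

1 | 4-(benzyloxy)-3-bromobenzaldehyde | O=Cc1ccc(OCc2ccccc2)c(Br)c1 | starting material
2 | 1-(benzyloxy)-2-bromo-4-(dimethoxymethyl)benzene | COC(OC)c1ccc(OCc2ccccc2)c(Br)c1 | intermediate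
3 | 4-bromo-2-methylbut-1-ene | C=C(C)CCBr | starting material
4 | (3-methylbut-3-en-1-yl)zinc bromide | C=C(C)CC[Zn]Br | intermediate
5 | 1-(benzyloxy)-4-(dimethoxymethyl)-2-(3-methylbut-3-en-1-yl)benzene | COC(OC)c1ccc(OCc2ccccc2)c(CCC(C)=C)c1 | intermediate
6 | (2S)-4-[2-(benzyloxy)-5-(dimethoxymethyl)phenyl]-2-methylbutyl benzoate | COC(OC)c1ccc(OCc2ccccc2)c(CC[C@H](C)COC(=O)c2ccccc2)c1 | intermediate
7 | (2S)-4-[2-(benzyloxy)-5-formylphenyl]-2-methylbutyl benzoate | O=Cc1ccc(OCc2ccccc2)c(CC[C@H](C)COC(=O)c2ccccc2)c1 | intermediate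
8 | 1-(2,4-dihydroxy-6-methoxyphenyl)ethan-1-one | CC(=O)c1c(O)cc(O)cc1OC | starting material
9 | 1-[4-(benzyloxy)-2-hydroxy-6-methoxyphenyl]ethan-1-one | CC(=O)c1c(O)cc(OCc2ccccc2)cc1OC | intermediate
10 | potassium 3-acetyl-6-(benzyloxy)-4-hydroxy-2-methoxyphenyl sulfate | CC(=O)c1c(O)cc(OCc2ccccc2)c(OS(=O)(=O)[O-])c1OC.[K+] | intermediate
11 | 1-[4-(benzyloxy)-3,6-dihydroxy-2-methoxyphenyl]ethan-1-one | CC(=O)c1c(O)cc(OCc2ccccc2)c(O)c1OC | intermediate
12 | 1-[4-(benzyloxy)-6-hydroxy-2,3-dimethoxyphenyl]ethan-1-one | CC(=O)c1c(O)cc(OCc2ccccc2)c(OC)c1OC | intermediate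
13 | 4-(benzyloxy)-3-[(3S)-4-hydroxy-3-methylbutyl]benzaldehyde | O=Cc1ccc(OCc2ccccc2)c(CC[C@H](C)CO)c1 | intermediate
14 | (2E)-1-[4-(benzyloxy)-6-hydroxy-2,3-dimethoxyphenyl]-3-{4-(benzyloxy)-3-[(3S)-4-hydroxy-3-methylbutyl]phenyl}prop-2-en-1-one | COc1c(OCc2ccccc2)cc(O)c(C(=O)/C=C/c2ccc(OCc3ccccc3)c(CC[C@H](C)CO)c2)c1OC | intermediate
15 | 7-(benzyloxy)-2-{4-(benzyloxy)-3-[(3S)-4-hydroxy-3-methylbutyl]phenyl}-3-hydroxy-5,6-dimethoxy-2,3-dihydro-4H-chromen-4-one (2,3-trans, both trans diastereomers; the two ring centres disappear in the next event) | COc1c(OCc2ccccc2)cc2OC(c3ccc(OCc4ccccc4)c(CC[C@H](C)CO)c3)C(O)C(=O)c2c1OC | intermediate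
16 | 7-(benzyloxy)-2-{4-(benzyloxy)-3-[(3S)-4-hydroxy-3-methylbutyl]phenyl}-3-hydroxy-5,6-dimethoxy-4H-chromen-4-one | COc1c(OCc2ccccc2)cc2oc(-c3ccc(OCc4ccccc4)c(CC[C@H](C)CO)c3)c(O)c(=O)c2c1OC | intermediate
17 | 3,7-dihydroxy-2-{4-hydroxy-3-[(3S)-4-hydroxy-3-methylbutyl]phenyl}-5,6-dimethoxy-4H-chromen-4-one | COc1c(O)cc2oc(-c3ccc(O)c(CC[C@H](C)CO)c3)c(O)c(=O)c2c1OC | target

**Step count**

Total steps: 8. Longest linear sequence: 5 (steps 1, 2, 3, 7, 8; the A-ring branch 4, 5, 6, 7, 8 is equally long).

**Three steps most likely to fail**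

1. Step 3, the new CuH hydro-benzoyloxylation. The peroxide may be reduced directly by L*CuH, oxidise the phosphine, or open Kharasch-type radical channels. The ee rests on known hydrocupration selectivity for methyl versus primary-alkyl substituents and should be checked on the first run. The fallback uses known chemistry and sets out from 5. CuH-catalysed enantioselective hydroboration with pinacolborane (CuCl, NaOt-Bu, the same DTBM-SEGPHOS antipode, THF, rt) gives (R)-2-{4-[2-(benzyloxy)-5-(dimethoxymethyl)phenyl]-2-methylbutyl}-4,4,5,5-tetramethyl-1,3,2-dioxaborolane F1. This has the same spatial arrangement; the descriptor changes only through CIP priorities. Oxidation with NaBO3·4H2O in THF–water gives (2S)-4-[2-(benzyloxy)-5-(dimethoxymethyl)phenyl]-2-methylbutan-1-ol F2. 1 M HCl in THF then unmasks the aldehyde, and the fallback comes back to the route at 13, which is carried into step 7 in place of 7.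

2. Step 7, the one-pot condensation/AFO oxidation. A 6'-methoxy group on a 2'-hydroxychalcone is known to divert part of the material to the aurone (5-exo attack at C-α) instead of the flavonol. The fallback sets out from 12 and 7. The condensation is run alone (KOH, EtOH) and chalcone 14 is isolated. Oxidative cyclisation with catalytic I2 in DMSO at 120 °C gives 7-(benzyloxy)-2-{4-(benzyloxy)-3-[(3S)-4-hydroxy-3-methylbutyl]phenyl}-5,6-dimethoxy-4H-chromen-4-one F3. Dimethyldioxirane in acetone/CH2Cl2 epoxidises C2=C3 to 7-(benzyloxy)-2-{4-(benzyloxy)-3-[(3S)-4-hydroxy-3-methylbutyl]phenyl}-2,3-epoxy-5,6-dimethoxy-2,3-dihydro-4H-chromen-4-one F4. Catalytic p-TsOH opens the epoxide to the flavonol, coming back to the route at 16.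

3. Step 5, the Elbs oxidation. It is regiospecific but typically stops at 25–45% conversion with recovered 9, and the lipophilic benzyl ether may react sluggishly in aqueous alkali. The fallback sets out from 9. Teuber oxidation with Fremy's salt ((KSO3)2NO, KH2PO4 buffer, acetone–water) gives the para-quinone 2-acetyl-5-(benzyloxy)-3-methoxycyclohexa-2,5-diene-1,4-dione F5. Reduction with aqueous Na2S2O4 gives the hydroquinone, coming back to the route at 11.

**Further compounds**

F1 | step 3 | (R)-2-{4-[2-(benzyloxy)-5-(dimethoxymethyl)phenyl]-2-methylbutyl}-4,4,5,5-tetramethyl-1,3,2-dioxaborolane | COC(OC)c1ccc(OCc2ccccc2)c(CC[C@H](C)CB2OC(C)(C)C(C)(C)O2)c1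
F2 | step 3 | (2S)-4-[2-(benzyloxy)-5-(dimethoxymethyl)phenyl]-2-methylbutan-1-ol | COC(OC)c1ccc(OCc2ccccc2)c(CC[C@H](C)CO)c1
F3 | step 7 | 7-(benzyloxy)-2-{4-(benzyloxy)-3-[(3S)-4-hydroxy-3-methylbutyl]phenyl}-5,6-dimethoxy-4H-chromen-4-one | COc1c(OCc2ccccc2)cc2oc(-c3ccc(OCc4ccccc4)c(CC[C@H](C)CO)c3)cc(=O)c2c1OC
F4 | step 7 | 7-(benzyloxy)-2-{4-(benzyloxy)-3-[(3S)-4-hydroxy-3-methylbutyl]phenyl}-2,3-epoxy-5,6-dimethoxy-2,3-dihydro-4H-chromen-4-one (both epoxide diastereomers) | COc1c(OCc2ccccc2)cc2OC3(c4ccc(OCc5ccccc5)c(CC[C@H](C)CO)c4)OC3C(=O)c2c1OC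
F5 | step 5 | 2-acetyl-5-(benzyloxy)-3-methoxycyclohexa-2,5-diene-1,4-dione | CC(=O)C1=C(OC)C(=O)C(OCc2ccccc2)=CC1=O
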